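**Retrosynthetic overview**

1. The target is the (2S)-flavanone (numbering O1, C2, C3, C4, C4a, C5 to C8, C8a; ring B primed). The last cut is the 4'-O-methoxymethyl ether.
2. O1–C8a and C6–prenyl are made in one operation. Ring C is closed by intramolecular SNAr of the C2 alkoxide of an open-chain (S)-aldol on C8a–F, and the 5-O-(2-methylbut-3-en-2-yl) ether of the flavanone then shifts [3,3] to C6, its only free ortho position.
3. Enabling feature: on ring A, C8a lies ortho to the C4 ketone, so O1–C8a=C4a–C4=O is a vinylogous ester and C8a–F its acyl-fluoride-like precursor. Ring A is therefore carried as a twofold-symmetric 2,6-difluoro-4-methoxyphenyl ketone whose two equivalent C–F bonds are replaced one after the other (first by the tertiary allyl oxide, the future O5 and C6 side chain, then by O1), so 5-OH/7-OMe and 6-/8-prenyl isomers cannot arise.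
4. C2 (S) is set before ring closure by copper-catalysed enantioselective β-borylation and oxidation of the chalcone from a Claisen–Schmidt condensation. Its C–O bond is not broken afterwards.
5. Ring order: rings A and B are bought as benzenes (3,5-difluoroanisole, 4-(methoxymethoxy)benzaldehyde); ring C is the only ring formed (step 5).

Key step: step 5

Remark: the sense of induction of the ferrocenyl diphosphine in step 4 is an assumption; the antipode meant is the one that places boron on the Si face of the chalcone β-carbon (S boronate). Flavanone numbering is used for all compounds, open-chain ones included.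

**Route**

Step 1
Reactants: 1 3,5-difluoroanisole; 2 N-methoxy-N-methylacetamide
Product: 4 ketone 1-(2,6-difluoro-4-methoxyphenyl)ethan-1-one, via aryllithium 3 (not isolated)
Conditions: n-BuLi (1.05 equiv), THF, −78 °C; then 2, −78 to 0 °C; 1 M HCl
Reagents that add atoms: n-butyllithium, [Li]CCCC (its lithium is carried in 3 only)
Why: Directed ortho-lithiation should take place only at the C–H flanked by both fluorines, the most acidic position of 1, and the aryllithium is acylated once because the chelated tetrahedral adduct of the N-methoxy-N-methylamide holds until the acidic quench.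

Step 2
Reactants: 4 ketone 1-(2,6-difluoro-4-methoxyphenyl)ethan-1-one; 5 2-methylbut-3-en-2-ol
Product: 7 aryl ether 1-[2-fluoro-4-methoxy-6-(2-methylbut-3-en-2-yloxy)phenyl]ethan-1-one, via potassium alkoxide 6 (not isolated)
Conditions: 5 (3 equiv), KN(SiMe3)2 (1.2 equiv), THF, 0 °C; then 4, 0 to 40 °C
Reagents that add atoms: potassium bis(trimethylsilyl)amide, C[Si](C)(C)[N-][Si](C)(C)C.[K+] (its potassium is carried in 6 only)
Why: SNAr (addition–elimination) ortho to the acetyl group: the two C–F bonds of 4 are equivalent so only one product can form, the excess of 5 should keep the ketone from resting as its enolate, and the alkoxy group once in place donates into the acetyl group and slows a second substitution.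

Step 3
Reactants: 7 aryl ether 1-[2-fluoro-4-methoxy-6-(2-methylbut-3-en-2-yloxy)phenyl]ethan-1-one; 8 4-(methoxymethoxy)benzaldehyde
Product: 10 (E)-1-[2-fluoro-4-methoxy-6-(2-methylbut-3-en-2-yloxy)phenyl]-3-[4-(methoxymethoxy)phenyl]prop-2-en-1-one, via racemic aldol 9 (not isolated)
Conditions: KOH (aq, 2 equiv), EtOH, 0 °C to rt
Reagents that add atoms: none
Why: Claisen–Schmidt condensation (crossed aldol addition to 9, then E1cB loss of water to the conjugated E-enone): the hindered carbonyl of 7 should not self-condense, and a short contact time at or below room temperature in a protic medium should leave the aryl fluoride and the tertiary allyl ether intact.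

Step 4
Reactants: 10 (E)-1-[2-fluoro-4-methoxy-6-(2-methylbut-3-en-2-yloxy)phenyl]-3-[4-(methoxymethoxy)phenyl]prop-2-en-1-one
Product: 12 (3S)-1-[2-fluoro-4-methoxy-6-(2-methylbut-3-en-2-yloxy)phenyl]-3-hydroxy-3-[4-(methoxymethoxy)phenyl]propan-1-one, via (S)-boronate 11 (not isolated)
Conditions: CuCl (3 mol %), NaOtBu (5 mol %), (R)-1-[(S)-2-(diphenylphosphino)ferrocenyl]ethyldicyclohexylphosphine (3 mol %), B2pin2 (1.1 equiv), MeOH (2 equiv), THF, rt; then NaBO3·4H2O, THF/H2O, rt
Reagents that add atoms: bis(pinacolato)diboron, CC1(C)OB(OC1(C)C)B1OC(C)(C)C(C)(C)O1 (its boron is carried in 11 only); sodium perborate, O[B-]1(O)OO[B-](O)(O)OO1.[Na+].[Na+] (source of the hydroxyl oxygen, the later O1)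
Why: Copper-catalysed enantioselective conjugate borylation of an enone (the boryl–copper species adds to the β-carbon and methanol protonates the copper enolate), in which the chiral diphosphine should direct boron to the Si face to set C2 as S, followed by perborate oxidation that replaces C–B by C–O with retention.

Step 5
Reactants: 12 (3S)-1-[2-fluoro-4-methoxy-6-(2-methylbut-3-en-2-yloxy)phenyl]-3-hydroxy-3-[4-(methoxymethoxy)phenyl]propan-1-one
Product: 16 (2S)-5-hydroxy-7-methoxy-2-[4-(methoxymethoxy)phenyl]-6-(3-methylbut-2-en-1-yl)-2,3-dihydro-4H-chromen-4-one, via sodium alkoxide 13 (not isolated), via flavanone allyl ether 14 (not isolated), via ortho-dienone 15 (not isolated)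
Conditions: NaH (1.0 equiv), THF, 0 °C to rt; then AcOH (0.05 equiv), toluene added, THF distilled off, 110 °C
Reagents that add atoms: sodium hydride, [Na+].[H-] (its sodium is carried in 13 only)
Why: NaH turns the C2 hydroxyl into alkoxide 13, whose oxygen adds to C8a, the fluorine-bearing ring A carbon ortho to the C4 ketone, the charge being taken up by C4a–C4=O until fluoride leaves (addition–elimination SNAr) to give 14; on heating, the tertiary allyl ether on O5 then shifts [3,3] to C6 and dienone 15 enolises to the chelated 5-hydroxy arene. Both events have close precedent: intramolecular SNAr of alkoxide or enolate oxygen on 2-fluoroaryl ketones to chroman-4-ones and chromones, and the aromatic Claisen rearrangement of aryl 1,1-dimethylallyl ethers to ortho-prenyl phenols. Ring C (O1, C2, C3, C4, C4a, C8a) closes in a 6-endo-trig mode, as an oxa-conjugate addition to C8a=C4a–C4=O, and the closure forces the C4 carbonyl into the plane of ring A against the bulky group on O5, which should ease the sigmatropic shift that follows. No stereocentre of the product is made here: C2 stays S because its C–O bond is never broken (oxygen is the reacting atom), and the C6 centre of 15 vanishes on enolisation. Regiochemistry is fixed by the substrate, since C8a carries the only fluorine and C6 is the only free ortho position of O5 (the other is C4a), so O1 and O5 are told apart and the prenyl group cannot reach C8. The selectivity that is needed is ring closure ahead of retro-aldol cleavage or dehydration of the aldolate, and no base-induced opening of the flavanone; it should rest on the intramolecular six-membered closure, the tight sodium ion pair in THF at low temperature, a single equivalent of base that is buffered before heating, and the absence of a free phenol on ring A, which as a phenoxide would deactivate C8a.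

Step 6
Reactants: 16 (2S)-5-hydroxy-7-methoxy-2-[4-(methoxymethoxy)phenyl]-6-(3-methylbut-2-en-1-yl)-2,3-dihydro-4H-chromen-4-one
Product: 17 (2S)-5-hydroxy-2-(4-hydroxyphenyl)-7-methoxy-6-(3-methylbut-2-en-1-yl)-2,3-dihydro-4H-chromen-4-one
Conditions: 3 M HCl (aq), MeOH, 40 °C
Reagents that add atoms: none
Why: Acid-catalysed acetal exchange should remove the methoxymethyl ether under conditions mild enough to leave the prenyl group next to the hydrogen-bonded 5-OH uncyclised and the flavanone ring closed, so that C2 stays S.

**Compound list**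

1 | 3,5-difluoroanisole | COc1cc(F)cc(F)c1 | starting material
2 | N-methoxy-N-methylacetamide | CC(=O)N(C)OC | starting material
3 | (2,6-difluoro-4-methoxyphenyl)lithium (not isolated) | [Li]c1c(F)cc(OC)cc1F | intermediate
4 | 1-(2,6-difluoro-4-methoxyphenyl)ethan-1-one | CC(=O)c1c(F)cc(OC)cc1F | intermediate
5 | 2-methylbut-3-en-2-ol | CC(C)(O)C=C | starting material
6 | potassium 2-methylbut-3-en-2-olate (not isolated) | CC(C)([O-])C=C.[K+] | intermediate
7 | 1-[2-fluoro-4-methoxy-6-(2-methylbut-3-en-2-yloxy)phenyl]ethan-1-one | CC(=O)c1c(F)cc(OC)cc1OC(C)(C)C=C | intermediate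
8 | 4-(methoxymethoxy)benzaldehyde | COCOc1ccc(C=O)cc1 | starting material
9 | racemic 1-[2-fluoro-4-methoxy-6-(2-methylbut-3-en-2-yloxy)phenyl]-3-hydroxy-3-[4-(methoxymethoxy)phenyl]propan-1-one (not isolated) | O=C(CC(O)c1ccc(OCOC)cc1)c1c(F)cc(OC)cc1OC(C)(C)C=C | intermediate
10 | (E)-1-[2-fluoro-4-methoxy-6-(2-methylbut-3-en-2-yloxy)phenyl]-3-[4-(methoxymethoxy)phenyl]prop-2-en-1-one | COCOc1ccc(/C=C/C(=O)c2c(F)cc(OC)cc2OC(C)(C)C=C)cc1 | intermediate
11 | (3S)-1-[2-fluoro-4-methoxy-6-(2-methylbut-3-en-2-yloxy)phenyl]-3-[4-(methoxymethoxy)phenyl]-3-(4,4,5,5-tetramethyl-1,3,2-dioxaborolan-2-yl)propan-1-one (not isolated) | O=C(C[C@@H](c1ccc(OCOC)cc1)B1OC(C)(C)C(C)(C)O1)c1c(F)cc(OC)cc1OC(C)(C)C=C | intermediate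
12 | (3S)-1-[2-fluoro-4-methoxy-6-(2-methylbut-3-en-2-yloxy)phenyl]-3-hydroxy-3-[4-(methoxymethoxy)phenyl]propan-1-one | O=C(C[C@@H](c1ccc(OCOC)cc1)O)c1c(F)cc(OC)cc1OC(C)(C)C=C | intermediate
13 | sodium (1S)-3-[2-fluoro-4-methoxy-6-(2-methylbut-3-en-2-yloxy)phenyl]-1-[4-(methoxymethoxy)phenyl]-3-oxopropan-1-olate (not isolated) | O=C(C[C@@H](c1ccc(OCOC)cc1)[O-])c1c(F)cc(OC)cc1OC(C)(C)C=C.[Na+] | intermediate
14 | (2S)-7-methoxy-2-[4-(methoxymethoxy)phenyl]-5-(2-methylbut-3-en-2-yloxy)-2,3-dihydro-4H-chromen-4-one (not isolated) | COc1cc2c(c(OC(C)(C)C=C)c1)C(=O)C[C@@H](c1ccc(OCOC)cc1)O2 | intermediate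
15 | (2S)-7-methoxy-2-[4-(methoxymethoxy)phenyl]-6-(3-methylbut-2-en-1-yl)-2,3-dihydro-4H-chromene-4,5(6H)-dione, either configuration at C6 (not isolated) | COC1=CC2=C(C(=O)C1CC=C(C)C)C(=O)C[C@@H](c1ccc(OCOC)cc1)O2 | intermediate
16 | (2S)-5-hydroxy-7-methoxy-2-[4-(methoxymethoxy)phenyl]-6-(3-methylbut-2-en-1-yl)-2,3-dihydro-4H-chromen-4-one | COc1cc2c(c(O)c1CC=C(C)C)C(=O)C[C@@H](c1ccc(OCOC)cc1)O2 | intermediate
17 | (2S)-5-hydroxy-2-(4-hydroxyphenyl)-7-methoxy-6-(3-methylbut-2-en-1-yl)-2,3-dihydro-4H-chromen-4-one | COc1cc2c(c(O)c1CC=C(C)C)C(=O)C[C@@H](c1ccc(O)cc1)O2 | target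

**Step count**

Total steps: 6. Longest linear sequence: 6 steps (1 to 17); compounds 2, 5 and 8 are bought and enter directly.

**Steps most likely to fail, with fallbacks**

Step 5. The sodium aldolate may cleave by retro-aldol reaction or dehydrate before it closes onto C8a, and residual base may open the flavanone once formed; each process would cost material and enantiopurity. The fallback sets out from 12 and avoids any stoichiometric base. The hydroxyl is silylated (Me3SiCl, imidazole, CH2Cl2, 0 °C) to give (3S)-1-[2-fluoro-4-methoxy-6-(2-methylbut-3-en-2-yloxy)phenyl]-3-[4-(methoxymethoxy)phenyl]-3-(trimethylsilyloxy)propan-1-one F1. The ring is then closed by fluoride-catalysed silyl-transfer SNAr (Bu4N[Ph3SiF2] 10 mol %, DMF, rt): fluoride strips the silyl group, the oxygen closes onto C8a, and the fluoride it expels carries the chain. The route is rejoined at 14, which is purified and heated in toluene on its own.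

Step 2. The tertiary alkoxide may act as a base on the methyl ketone, so that enolate formation stalls the substitution or leads to self-condensation. The fallback sets out from 1 and moves the substitution to a carbonyl compound that cannot enolise. Lithiation as in step 1 and a DMF quench give 2,6-difluoro-4-methoxybenzaldehyde F2, which also activates the ring more strongly. One fluorine is replaced with alkoxide 6 (THF, 0 °C) to give 2-fluoro-4-methoxy-6-(2-methylbut-3-en-2-yloxy)benzaldehyde F3. Addition of MeMgBr (THF, −78 °C) gives racemic 1-[2-fluoro-4-methoxy-6-(2-methylbut-3-en-2-yloxy)phenyl]ethan-1-ol F4, and oxidation of this benzylic alcohol (MnO2, CH2Cl2) rejoins the route at 7.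

Step 4. Facial selectivity of the boryl–copper addition may be poor, because the doubly ortho-substituted aroyl group is twisted out of the enone plane and gives the catalyst little to distinguish the faces. The fallback sets out from 10 and sets the C2 oxygen by epoxidation instead. A Juliá–Colonna epoxidation (poly-D-leucine, urea–H2O2, DBU, THF, rt) should give [(2S,3R)-3-[4-(methoxymethoxy)phenyl]oxiran-2-yl][2-fluoro-4-methoxy-6-(2-methylbut-3-en-2-yloxy)phenyl]methanone F5. Reductive cleavage of the Cα–O bond (SmI2, THF/MeOH, −90 °C) leaves the benzylic C–O bond and its configuration untouched and rejoins the route at 12.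

**Further compounds**

F1 | step 5 | (3S)-1-[2-fluoro-4-methoxy-6-(2-methylbut-3-en-2-yloxy)phenyl]-3-[4-(methoxymethoxy)phenyl]-3-(trimethylsilyloxy)propan-1-one | O=C(C[C@@H](c1ccc(OCOC)cc1)O[Si](C)(C)C)c1c(F)cc(OC)cc1OC(C)(C)C=C
F2 | step 2 | 2,6-difluoro-4-methoxybenzaldehyde | O=Cc1c(F)cc(OC)cc1F
F3 | step 2 | 2-fluoro-4-methoxy-6-(2-methylbut-3-en-2-yloxy)benzaldehyde | O=Cc1c(F)cc(OC)cc1OC(C)(C)C=C
F4 | step 2 | racemic 1-[2-fluoro-4-methoxy-6-(2-methylbut-3-en-2-yloxy)phenyl]ethan-1-ol | CC(O)c1c(F)cc(OC)cc1OC(C)(C)C=C
F5 | step 4 | [(2S,3R)-3-[4-(methoxymethoxy)phenyl]oxiran-2-yl][2-fluoro-4-methoxy-6-(2-methylbut-3-en-2-yloxy)phenyl]methanone | O=C(c1c(F)cc(OC)cc1OC(C)(C)C=C)[C@H]1O[C@@H]1c1ccc(OCOC)cc1
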